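**Retrosynthetic overview**
1. Assumption: target 6 has no stereocentre, so "single enantiomer" is read as the single (E,E) geometric isomer. No ring is formed in the route, since both benzene rings are bought in 5.
2. Last disconnection: cut both Cα=Cβ bonds at once. This gives bis(malonamic acid) 4 plus two equivalents of 4-hydroxybenzaldehyde 5. The forward reaction is a double decarboxylative Knoevenagel–Doebner olefination catalysed only by the substrate's own N4–H. This is the new step, and it sets both E-alkenes.
3. 4 comes from di-tert-butyl ester 3 by acidolysis.
4. First disconnection: cut both amide C–N bonds of 3. This gives unprotected spermidine 1 plus tert-butyl methyl malonate 2, joined by primary-amine-selective ester aminolysis with no N-protecting group.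

**Step 1**
Reactants: 1 spermidine; 2 tert-butyl methyl malonate
Product: 3 N1,N8-bis(3-tert-butoxy-3-oxopropanoyl)spermidine. Both terminal nitrogens carry a –C(O)CH2CO2tBu group and the central N4–H is free.
Conditions: 2 (4 equiv), MeOH (3 M), 55 °C, 48 h. Extract into cold 5% citric acid, which leaves excess 2 in the organic layer, then basify with Na2CO3 and extract with CH2Cl2.
Reagents that add atoms: tert-butyl methyl malonate, COC(=O)CC(=O)OC(C)(C)C (MeOH is lost)
Why: Uncatalysed ester aminolysis is strongly sterically biased, so the two unhindered primary amines attack the activated methyl ester while the acyclic secondary N4 and the t-Bu esters stay untouched. This is the same discrimination that underlies terminal trifluoroacetylation of polyamines with ethyl trifluoroacetate. The inert t-Bu ester also prevents malonate cross-linking or macrocyclisation.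

**Step 2**
Reactants: 3
Product: 4 N1,N8-bis(carboxyacetyl)spermidine (the bis-malonamic acid), handled as its N4 trifluoroacetate salt
Conditions: TFA/CH2Cl2 (1:1), 0 °C to rt, 3 h. Concentrate at ≤30 °C, triturate with Et2O, and use directly.
Reagents that add atoms: none (trifluoroacetate is only a counter-ion and is not carried into 6)
Why: This is acid-mediated t-butyl ester cleavage with loss of isobutylene. The amides and the protonated amine are inert, and the low temperature avoids premature decarboxylation of the malonamic acids.

**Step 3 (key step)**
Reactants: 4 bis-malonamic acid (TFA salt); 5 4-hydroxybenzaldehyde
Product: 6 N1,N8-bis[(E)-p-coumaroyl]spermidine (target, free base)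
Conditions: 5 (2.5 equiv), 2,6-lutidine (1.1 equiv, only to neutralise TFA), no added amine catalyst, EtOH/DMSO 4:1 (0.4 M), 80 °C, 24 h, N2, dark. Then treat with 0.5 M HCl/MeOH to hydrolyse any aminals, load on SCX, and release with 2 M NH3/MeOH.
Reagents that add atoms: 4-hydroxybenzaldehyde, O=Cc1ccc(O)cc1 (its ArCH= unit is retained; 2 CO2 and 2 H2O are lost)
Why: Proposed new method: a substrate-autocatalysed double decarboxylative Knoevenagel–Doebner olefination, in which the N4 ammonium/carboxylate zwitterion of 4 acts as a built-in "piperidinium acetate" (0.5 equiv of amine per reacting site); N4 condenses with 5 to give a p-hydroxy-stabilised iminium ion, a malonamic-acid enol of the same or a second molecule adds in Mannich fashion, and the β-ammonio acid collapses by anti-periplanar decarboxylative elimination (or via the arylidene half-acid, whose quinone-methide tautomer is a vinylogous β-keto acid), releasing CO2, regenerating N4–H and placing aryl and carboxamide anti, so both E-alkenes are set here by the anti elimination and reinforced by the thermodynamic preference for the conjugated E isomer; irreversible CO2 loss pulls the reversible iminium and aminal resting states forward, the electron-rich coumaramide is too poor a Michael acceptor for N4 to attack, and the free phenols are tolerated; the closest known reaction type is the piperidine/pyridine- or proline-mediated Knoevenagel–Doebner condensation of malonic acid or N-aryl malonamic acids with hydroxybenzaldehydes, which to my knowledge has not been shown with an unprotected polyamine's internal amine as the sole catalyst or two-fold on a zwitterionic bis(malonamic acid).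

**Compound list**
1 | spermidine | NCCCCNCCCN | starting material
2 | tert-butyl methyl malonate | COC(=O)CC(=O)OC(C)(C)C | starting material
3 | N1,N8-bis(3-tert-butoxy-3-oxopropanoyl)spermidine | CC(C)(C)OC(=O)CC(=O)NCCCCNCCCNC(=O)CC(=O)OC(C)(C)C | intermediate
4 | N1,N8-bis(carboxyacetyl)spermidine (used as N4·TFA salt) | OC(=O)CC(=O)NCCCCNCCCNC(=O)CC(=O)O | intermediate
5 | 4-hydroxybenzaldehyde | O=Cc1ccc(O)cc1 | starting material
6 | N1,N8-bis[(E)-p-coumaroyl]spermidine, C25H31N3O4 | O=C(/C=C/c1ccc(O)cc1)NCCCCNCCCNC(=O)/C=C/c1ccc(O)cc1 | target

**Total step count:** 3. **Longest linear sequence:** 3.

**Steps most likely to fail**
1. **Step 3 (proposed new step).**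
   - Risks: the acyclic N4 may be too weak an iminium catalyst, or it may be parked as an N-acyl aminal. Premature decarboxylation would give N-acetyl ends. The second condensation may stall.
   - Fallback (known chemistry, different disconnection): form the amide bonds with the alkene already in place. Treat spermidine with CF3CO2Et, then Boc2O, then K2CO3/MeOH to give N4-Boc-spermidine. Couple this with commercial (E)-p-coumaric acid using EDC/HOBt, then remove Boc with TFA.
2. **Step 1.**
   - Risks: sluggish aminolysis may leave mono-acylated material, or some N4 acylation may occur.
   - Fallback: replace kinetic selectivity with protection. Prepare N4-Boc-spermidine as above and couple it with mono-tert-butyl malonate using EDC/HOBt. The TFA step then removes Boc and both t-Bu esters together and converges on the same 4.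
3. **Step 2.**
   - Risks: 4 may decarboxylate, or the polar salt may be hard to handle.
   - Fallback: reverse the order of events. Condense diester 3 with 5 first in an ordinary Knoevenagel reaction to give the bis(arylidene malonamate). Then cleave the t-Bu esters and decarboxylate the arylidene half-acids, assisted by the p-OH groups, to give the E-alkenes. The free malonamic acid is then never isolated.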